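4 questions stood on the flasks below, and I had two earlier runs to answer them with.

| flask | L | temperature | remark | time |
|---|---|---|---|---|
| oak | 1.3 M | 60 °C | run made earlier |  |
| alder | 3 M | 90 °C | run made earlier |  |
| beta | 2.0 M | 115 °C |  | 50 min |
| zeta | 2.0 M | 65 °C |  | 50 min |
| delta | 2.0 M | 90 °C |  | 50 min |

| run | time / min | D / % |
|---|---|---|
| oak | 90.0 | 25.8 |
| oak | 300 | 39.2 |
| oak | 480 | 38.5 |
| oak | 720 | 33.2 |
| alder | 20.0 | 31.2 |
| alder | 60.0 | 23.0 |
| alder | 90.0 | 22.2 |
| alder | 180 | 21.3 |

(readings scatter by 0.3 percentage points)

- the flask that comes out highest in amount of D, in percent of the L charged, or "all alike" when all lie within 1.5 percentage points (beta / zeta / delta / all alike)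
- D at the end, in percent of the L charged, beta
- D at the end, in percent of the L charged, zeta
- D at the end, in percent of the L charged, delta

- a reading or a percentage of D counts all its forms, free or not

I went through delta in slow motion, since delta shares its temperature with alder. In the first instants L stood at its charge and D at nothing, so D had to rise. In the middle D passed a peak: alder read 31.2% at 20.0 min and less at each later reading, so its peak lay before 60.0 min.

What mattered next was the fall. I took alder's last reading, 21.3%, as its plateau. The excess of D over it shrank from 9.9 percentage points to 1.7 points in 40.0 min. That gave 22.7 min. This is τ, the relaxation time, the time in which the excess of D over its plateau shrinks by a factor e.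

I went round once more and held τ against a reading not used to make it. At 90.0 min τ left an excess of 0.45 points, but alder read 0.9 points above its last reading, more than τ left. The gap was 0.45 points against a scatter of 0.3 points, so I kept τ but held the plateau as a rough one, with a slow downward drift not ruled out.

The end of delta's run lay 30.0 min past alder's first reading, longer than τ. On alder's curve the excess was then 2.6 points, which gave 23.9%. I committed to that for delta, as a rough figure, since delta's charge of 2.0 M is lower than alder's 3 M. Beta, hotter than alder, I put on alder's plateau, below delta. Zeta, at 65 °C, I held to be still rising at 50 min, earlier than oak's highest reading at 300 min.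

The forecast named delta highest, with 28% for beta, 26% for zeta and 30% for delta, and said “Beta is already at its plateau, perhaps with some drift”. The flasks gave 19.4% for beta, 23.0% for zeta and 26.6% for delta, so delta came out highest.

    L + D ⇌ G, settled at all times (K = 0.738 L mol⁻¹, ΔH = −11.0 kJ mol⁻¹)
    D ⇌ Q (K = 1.97, k = 0.00109 s⁻¹, Ea = 120 kJ mol⁻¹, ΔH = −13.0 kJ mol⁻¹)
    L ⇌ D (K = 6.35, k = 0.00131 s⁻¹, Ea = 95.0 kJ mol⁻¹, ΔH = −67.0 kJ mol⁻¹)
    2 L → E (k = 2.76 × 10⁻⁴ L mol⁻¹ s⁻¹, Ea = 70.0 kJ mol⁻¹)
    (constants at 90 °C)

Delta stood 2.7 points above my figure, which came from alder's heavier charge. Delta at 500 min held 22.9%, and I used that as a rough plateau for delta. This left delta an excess of 3.7 points at 50 min. The neighbouring flask was delta stopped at 30 min. Carried back by τ, 22.7 min, over 20.0 min, that excess gave 31.8%. The neighbouring flask read 30.9%.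

The earlier runs and the new flask were computed for substances that don't exist, noise included.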